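Atom labels C1–C11 follow tricyclo[5.4.0.0^2,8]undecane (longipinane) numbering and are kept for all bicyclic and monocyclic precursors.

## The problem

Target 26 is a cyclobutane (C1–C2–C8–C7) whose two diagonals are bridged on opposite faces. C1 and C8 are joined by the enone unit C11(=O)–C10=C9(CH3), and C2 and C7 by the chain C3–C4–C5–C6 of the seven-membered ring. Four of the six stereocentres (C1, C2, C7, C8) are locked by this cage: once both bridges exist, only one relative arrangement is possible, with the C2 methyl and the C7 hydrogen on the enone side. Their absolute sense therefore reduces to telling C1 (ketone side) from C8 (methyl-alkene side). C3 and C5 carry trans oxygens with two different acyl groups and hang below the cage close to a local mirror plane through C2 and C7. C1 and C8 look alike from there, so the cage cannot be relied on to direct reagents at C3 or C5; each needs its own control, and the two oxygens must be told apart. C6 is quaternary and bonded to the ring carbon C7, a congested bond. The fragile elements are the conjugated senecioate (base, deconjugation), the enone, and above all the strained ring beside C11: a C7/C11 dione that cannot enolise is open to retro-Claisen cleavage, and a hydroxyl at C7 beside a C11 carbonyl is a 2-acylcyclobutanol that opens by retro-aldol. The enabling feature is that C1 and C8 both flank C7 and are spanned by C11–C10–C9, so with C7 as a ketone the core is a 3,3-disubstituted cyclobutanone bridged at both α-carbons by a but-2-enoyl unit.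

## Retrosynthesis

**C9=C10 last (26 from 25).** No skeletal bond is cut; the alkene is introduced by palladium-mediated dehydrogenation of the C11 silyl enol ether 25. Carrying C11 as an enol ether rather than as a ketone or enone removes the electron sink needed for retro-aldol opening of the C1–C7 bond while C7 bears oxygen. It also leaves C5 as the only ketone when that centre is reduced, and it is already the substrate of the final oxidation. The forward step must find the single β-hydrogen at C9 and leave both esters alone.

**C7–H (25 from 24 from 23).** The C7–O bond is cut. The tertiary hydroxyl is the scar of ring closure onto the C7 ketone. Elimination is impossible (C6 is quaternary, C1 and C8 are bridgeheads) and a C7 cation would rearrange, so a radical deoxygenation through the methyl oxalate 24 is chosen. The seven-membered ring leaves only one face for the incoming hydrogen. The step is placed after C5 has become an ester (23), so that the C7 radical has no β-ketone to migrate.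

**C5 and the two esters (23 from 21 and 22; 21 from 20).** The C5–O acyl bond and the C5–H bond are cut. The esters are distinguished by the order in which the oxygens appear: C3–O arrives with the aldol and is senecioylated before C5 is a carbinol. The C5 ketone of 20 lies between quaternary C6 and methylene C4, the textbook case for an oxazaborolidine-catalysed reduction, so its configuration is set by the catalyst.

**C6–C7 (20 from 18).** This cut gives a C6 enolate and the C7 ketone left by the annulation. It is preferred to closures at C3–C4 or C4–C5 because it uses that carbonyl directly and closes onto a carbon held rigidly beside the anchor of the chain. The enolate must be regiodefined, since a C4 enolate would close a five-membered ring onto C7. The isopropenyl ketone 18 meets this need: conjugate hydride addition gives only the C5=C6 enolate, without electrophilic halogenation that the enol ether would not survive. The precursor is bicyclic, with one ring and two stereocentres fewer.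

**C3–C4 (18 from 16 and 17; 16 from 13 and 14).** Aldol disconnection to aldehyde 13 and the methyl ketone 14. A chiral boron enolate is asked to set C3 and to ignore the C7 ketone. Acid chloride 17 then caps the C3 oxygen.

**Adjusting C3 and C11 (13 from 12 from 11).** The acetal of 11 is opened to the aldehyde 12 while acid is still tolerated. C11, the only enolisable carbonyl, is then masked as the silyl enol ether 13.

**C8–C9 and C1–C11 (11 from 6, 8 and amine 7).** Both bonds of the three-carbon bridge are cut. The precursor is the achiral cyclobutanone 6, so one operation must close the six-membered ring and create C1, C2 and C8 in one absolute sense. Stepwise α-alkylation and acylation would need several steps and a Claisen closure that is thermodynamically uphill for a non-enolisable dione. 11 is (1R,5R,7R), the cage sense of 26.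

**Four-membered ring (6 from 5; 5 from 2 and 3; 2 from 1).** A ketene [2+2] cycloaddition onto the 1,1-disubstituted alkene 2, then dechlorination, gives 6. The ring is bought at the outset from commodity materials, and the branched acetal is the group that later biases the face.

## Roads not taken

Alternative 1: A terpene cyclase of the longipinene class would take (2E,6E)-farnesyl diphosphate A1 to α-longipinene A2, forming C6–C7, C1–C7 and C2–C8 and all three rings in one cation cascade. Oxidations at C11, C3 and C5 would follow. For the carbon skeleton and the four cage stereocentres this is better than the chosen plan, since one step replaces about nine. Its weakness is the oxygen pattern. C11 is allylic and accessible, but C3 and C5 are neopentyl methylenes with no handle. They would have to be hydroxylated site-selectively, trans to each other, and in a way that lets two different acyl groups be placed, which means finding or evolving oxygenases or accepting unselective C–H oxidation. An enzyme giving the correct enantiomer of A2 must also be at hand. The chosen plan sets against this that every oxygen (C3, C5, C11) arrives inside a building block at a defined position and that each stereocentre has a named controller.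

Alternative 2: An intramolecular Diels–Alder reaction of a silyloxydiene onto an isopropenyl ketone would form C2–C8 and C1–C11 and give the cis-fused bicyclo[5.4.0]undecenone A3 with six- and seven-membered rings at once. The reaction type is well precedented, the quaternary C2 is set cleanly, and the C3 and C5 oxygens are differentiated from the start, which the chosen plan achieves only by ordering its steps. The weak point is the four-membered ring. The C1–C7 bond remains for the end, as a displacement by the C1 enolate at C7, a secondary neopentyl carbon beside the gem-dimethyl C6, in a four-membered closure. The cycloaddition must also close a seven-membered ring through its tether, with facial control resting on remote stereocentres. The chosen plan makes the cyclobutane first by a [2+2] and closes every later ring onto it.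

Alternative 3: A lithium enolate of an acetyl group on C2 would add to a C5 aldehyde (C4–C5, seven-membered ring). The aldolate would add to 3-methylbutanal A5, and hydride transfer to the C3 ketone would give A4, the target lacking only the senecioyl group. This endgame sets C5 and C3 anti and installs the isovalerate in one operation; the chosen plan needs an aldol, a reduction and two acylations for the same result. Its weak points lie elsewhere. It presupposes the complete cage with the C6–C7 bond and the enone already in place, which is the hard part. The aldehyde face must be chosen relative to a cage that lies on a local mirror plane, so the absolute sense at C5, and through it at C3, is poorly controlled. A strong base meets an enone with γ-hydrogens, and the seven-membered aldol is reversible. The chosen plan answers with reagent control at C3 and C5 and with a ring closure (C6–C7) that creates the difficult quaternary–ring bond itself.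

Key step: step 4

Assumption: the hand of the chloroborane (step 7) is assigned from steric models, and the antipode is used without other change if the sense proves opposite. For amine 7 (step 4), the enantiomer that gives 11 as drawn is meant. Both reagents are available in either hand.

## Route

Step 1
Reactants: 1 methacrolein
Product: 2 3,3-dimethoxy-2-methylprop-1-ene
Conditions: HC(OMe)3, MeOH, NH4NO3 (cat.), rt
Reagents that add atoms: trimethyl orthoformate, COC(OC)OC
Why: Acid-catalysed acetalisation with the orthoformate as methoxy donor and water scavenger; the mild ammonium salt should avoid conjugate addition of methanol to the enal.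

Step 2
Reactants: 2 3,3-dimethoxy-2-methylprop-1-ene; 3 trichloroacetyl chloride
Product: 5 2,2-dichloro-3-(dimethoxymethyl)-3-methylcyclobutan-1-one (racemic), via dichloroketene 4 (not isolated)
Conditions: Zn–Cu couple, DME, Et2O, reflux, slow addition of 3
Reagents that add atoms: none
Why: Ketene [2+2] cycloaddition: zinc dechlorinates 3 to dichloroketene, whose carbonyl carbon bonds to the CH2 terminus of the 1,1-disubstituted alkene, so the quaternary carbon ends up at ring position 3. DME ties up ZnCl2 and should spare the acetal.

Step 3
Reactants: 5 2,2-dichloro-3-(dimethoxymethyl)-3-methylcyclobutan-1-one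
Product: 6 3-(dimethoxymethyl)-3-methylcyclobutan-1-one
Conditions: Zn dust, NH4Cl, MeOH, rt
Reagents that add atoms: none
Why: Zinc reduction of the α,α-dichloroketone; the weak proton source in methanol should leave the acetal intact, and the product is achiral with two enantiotopic α-methylenes.

Step 4
Reactants: 6 3-(dimethoxymethyl)-3-methylcyclobutan-1-one; 7 trans-2,5-diphenylpyrrolidine (whichever enantiomer gives (1R,5R,7R)-11); 8 (E)-but-2-enoyl chloride
Product: 11 (1R,5R,7R)-7-(dimethoxymethyl)-4,7-dimethylbicyclo[3.1.1]heptane-2,6-dione (C4 epimers), via enamine 9 (not isolated), via iminium chloride 10 (not isolated)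
Conditions: 7, 4 Å MS, PPTS (cat.), PhMe, 60 °C; then 8, MeCN, 0 → 80 °C; then NaOAc/AcOH buffer (pH 5), H2O–THF, rt
Reagents that add atoms: water, O
Why: Proposed new method: enamine 9 should attack the β-carbon of 8, directly or after N-acylation and a [3,3] shift, forming C8–C9 and leaving an iminium with a pendant ketene or acyl chloride; loss of the C1 proton regenerates an enamine that is C-acylated at C11 to give iminium 10, which buffered water hydrolyses to 11. The closest known reaction is the α,α′-annulation of pyrrolidine enamines of five- to eight-membered ketones with α,β-unsaturated acid chlorides to bicyclo[n.3.1]alkanediones; a cyclobutanone and an enantioselective version are untested. The six-membered ring closes by intramolecular C-acylation (6-enolendo-exo-trig) and must span the four-membered ring 1,3-diaxially, which forces both new bonds onto one face. That face is chosen when C8–C9 forms: the acyl unit should approach anti to the branched dimethoxymethyl group and syn to the methyl on the adjacent quaternary carbon, which fixes C2 with its methyl on the bridge side. The two α-carbons of 6 are enantiotopic; the twofold-symmetric amine makes the two enamine regioisomers diastereomeric, and only the one whose unshielded face coincides with the methyl face should react, which sets C1 and C8. The methyl-bearing C9 forms as a mixture and is erased in step 14. The symmetric ketone needs no regiocontrol, and hydrolysis is kept buffered and free of hydroxide or alkoxide because 11 is a non-enolisable 1,3-dione.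

Step 5
Reactants: 11 (1R,5R,7R)-7-(dimethoxymethyl)-4,7-dimethylbicyclo[3.1.1]heptane-2,6-dione
Product: 12 (1R,5R,6R)-4,6-dimethyl-2,7-dioxobicyclo[3.1.1]heptane-6-carbaldehyde (C4 epimers)
Conditions: TFA–H2O (9:1), CH2Cl2, 0 °C
Reagents that add atoms: water, O
Why: Acid hydrolysis of the acetal, done now because no acid-labile group is present yet; cold acidic medium avoids the base-triggered retro-Claisen cleavage of the dione.

Step 6
Reactants: 12 (1R,5R,6R)-4,6-dimethyl-2,7-dioxobicyclo[3.1.1]heptane-6-carbaldehyde
Product: 13 (1R,5R,6R)-4,6-dimethyl-7-oxo-2-[(triisopropylsilyl)oxy]bicyclo[3.1.1]hept-2-ene-6-carbaldehyde (C4 epimers)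
Conditions: TIPSOTf, Et3N, CH2Cl2, −20 → 0 °C
Reagents that add atoms: triisopropylsilyl trifluoromethanesulfonate, CC(C)[Si](C(C)C)(C(C)C)OS(=O)(=O)C(F)(F)F
Why: Soft enolisation and O-silylation; C10 is the only enolisable position, since the aldehyde sits on quaternary C2 and C1 and C8 are bridgeheads (Bredt's rule). The bulky enol ether masks C11 until step 14 and is the handle for the final dehydrogenation.

Step 7
Reactants: 13 (1R,5R,6R)-4,6-dimethyl-7-oxo-2-[(triisopropylsilyl)oxy]bicyclo[3.1.1]hept-2-ene-6-carbaldehyde; 14 3-methylbut-3-en-2-one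
Product: 16 (1R,5R,6R)-6-[(1R)-1-hydroxy-4-methyl-3-oxopent-4-en-1-yl]-4,6-dimethyl-2-[(triisopropylsilyl)oxy]bicyclo[3.1.1]hept-2-en-7-one (C4 epimers), via diisopinocampheylboron enolate 15 (not isolated)
Conditions: 14, (−)-Ipc2BCl, Et3N, Et2O, 0 °C; then 13, −78 → −20 °C; then MeOH, pH 7 buffer (no peroxide)
Reagents that add atoms: none
Why: Boron-mediated aldol of a methyl ketone forms C3–C4; the boron enolate should add to the aldehyde and not to the C7 ketone. Because the cage gives no facial bias, the isopinocampheyl ligands are relied on to set C3 (R), and the minor epimer is removed by chromatography. Peroxide-free work-up avoids Baeyer–Villiger oxidation of the cyclobutanone.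

Step 8
Reactants: 16 aldol adduct (as named in step 7); 17 3-methylbut-2-enoyl chloride
Product: 18 (1R)-1-[(1R,5R,6R)-4,6-dimethyl-7-oxo-2-[(triisopropylsilyl)oxy]bicyclo[3.1.1]hept-2-en-6-yl]-4-methyl-3-oxopent-4-en-1-yl 3-methylbut-2-enoate (C4 epimers)
Conditions: 17, pyridine, DMAP (cat.), CH2Cl2, 0 °C
Reagents that add atoms: none
Why: DMAP-catalysed acylation places the senecioate on the only hydroxyl present, which settles which oxygen carries which ester and blocks retro-aldol at C3–C4 in the next step. A weak base at low temperature limits deconjugation of the acyl group and β-elimination.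

Step 9
Reactants: 18 senecioate (as named in step 8)
Product: 20 (1S,2R,3R,7R,8R)-7-hydroxy-2,6,6,9-tetramethyl-5-oxo-11-[(triisopropylsilyl)oxy]tricyclo[5.4.0.0^2,8]undec-10-en-3-yl 3-methylbut-2-enoate (C9 epimers), via copper enolate 19 (not isolated)
Conditions: [(Ph3P)CuH]6, PhMe, −40 → 0 °C; then aq. NH4Cl
Reagents that add atoms: none
Why: Reductive aldol cyclisation: conjugate hydride addition to the 1,1-disubstituted enone gives only the tetrasubstituted C5=C6 enolate (monovalent copper), which adds to the strained C7 ketone (7-enolexo-exo-trig), forming C6–C7 and quaternary C6. The tether on the lower face of C2 can reach C7 only from the face anti to the C9–C11 bridge, so the hydroxyl ends syn to that bridge; with C11 masked the cyclobutanol has no carbonyl to fragment toward.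

Step 10
Reactants: 20 tricyclic hydroxy ketone (as named in step 9)
Product: 21 (1S,2R,3R,5R,7R,8R)-5,7-dihydroxy-2,6,6,9-tetramethyl-11-[(triisopropylsilyl)oxy]tricyclo[5.4.0.0^2,8]undec-10-en-3-yl 3-methylbut-2-enoate (C9 epimers)
Conditions: (S)-Me-CBS oxazaborolidine (0.3 equiv), catecholborane, PhMe, −78 → −30 °C; then MeOH, aq. NaHCO3
Reagents that add atoms: none
Why: Corey–Bakshi–Shibata reduction: C5 is the only ketone and lies between quaternary C6 (large) and methylene C4 (small), so the (S)-catalyst should deliver hydride to give 5R, trans to the C3 ester. Catecholborane is used because it does not hydroborate the enol ether or the alkenes.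

Step 11
Reactants: 21 diol (as named in step 10); 22 3-methylbutanoyl chloride
Product: 23 (1S,2R,3R,5R,7R,8R)-7-hydroxy-2,6,6,9-tetramethyl-5-[(3-methylbutanoyl)oxy]-11-[(triisopropylsilyl)oxy]tricyclo[5.4.0.0^2,8]undec-10-en-3-yl 3-methylbut-2-enoate (C9 epimers)
Conditions: 22, pyridine, DMAP, CH2Cl2, 0 °C → rt
Reagents that add atoms: none
Why: Acylation of the secondary C5 hydroxyl; the tertiary C7 hydroxyl, shielded by the bridge, should not compete.

Step 12
Reactants: 23 hydroxy diester (as named in step 11)
Product: 24 methyl (1S,2R,3R,5R,7R,8R)-2,6,6,9-tetramethyl-5-[(3-methylbutanoyl)oxy]-3-[(3-methylbut-2-enoyl)oxy]-11-[(triisopropylsilyl)oxy]tricyclo[5.4.0.0^2,8]undec-10-en-7-yl oxalate (C9 epimers)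
Conditions: ClCOCO2Me, Et3N, DMAP, CH2Cl2, 0 °C → rt
Reagents that add atoms: methyl chlorooxoacetate, COC(=O)C(Cl)=O
Why: Methyl oxalyl chloride is small and electrophilic enough to acylate hindered tertiary alcohols, and the mixed oxalate is an established radical precursor for tertiary C–O cleavage.

Step 13
Reactants: 24 tertiary methyl oxalate (as named in step 12)
Product: 25 (1R,2R,3R,5R,7S,8S)-2,6,6,9-tetramethyl-5-[(3-methylbutanoyl)oxy]-11-[(triisopropylsilyl)oxy]tricyclo[5.4.0.0^2,8]undec-10-en-3-yl 3-methylbut-2-enoate (C9 epimers)
Conditions: Bu3SnH, AIBN, PhMe, 110 °C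
Reagents that add atoms: none
Why: Radical deoxygenation of a tertiary oxalate: the stannyl radical adds to the oxalate carbonyl, the C7–O bond breaks, and the C7 radical takes hydrogen from Bu3SnH. The seven-membered ring holds C6 on the lower face, so hydrogen can only arrive syn to the C9–C11 bridge; with C5 already an ester there is no β-ketone for a Dowd–Beckwith acyl shift.

Step 14
Reactants: 25 silyl enol ether (as named in step 13)
Product: 26 (1R,2R,3R,5R,7S,8R)-2,6,6,9-tetramethyl-5-[(3-methylbutanoyl)oxy]-11-oxotricyclo[5.4.0.0^2,8]undec-9-en-3-yl 3-methylbut-2-enoate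
Conditions: Pd(OAc)2 (1.2 equiv), DMSO, 50 °C
Reagents that add atoms: none
Why: Saegusa–Ito oxidation: divalent palladium converts the enol ether to a palladium enolate, and β-hydride elimination of the only β-hydrogen (C9–H) gives the C9=C10 enone and removes the C9 stereocentre. C1 is a bridgehead, so no other alkene can form, and the esters are inert.

## Compound list

1 | methacrolein (2-methylprop-2-enal) | C=C(C)C=O | starting material
2 | 3,3-dimethoxy-2-methylprop-1-ene | C=C(C)C(OC)OC | intermediate
3 | trichloroacetyl chloride | O=C(Cl)C(Cl)(Cl)Cl | starting material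
4 | dichloroketene | ClC(Cl)=C=O | intermediate (not isolated)
5 | 2,2-dichloro-3-(dimethoxymethyl)-3-methylcyclobutan-1-one (racemic) | O=C1CC(C)(C(OC)OC)C1(Cl)Cl | intermediate
6 | 3-(dimethoxymethyl)-3-methylcyclobutan-1-one (achiral) | O=C1CC(C)(C(OC)OC)C1 | intermediate
7 | trans-2,5-diphenylpyrrolidine (one enantiomer; pyrrolidine stereocentres left unspecified in the SMILES of 7, 9 and 10) | N1C(c2ccccc2)CCC1c1ccccc1 | starting material
8 | (E)-but-2-enoyl chloride | C/C=C/C(Cl)=O | starting material
9 | trans-1-[3-(dimethoxymethyl)-3-methylcyclobut-1-en-1-yl]-2,5-diphenylpyrrolidine (both alkene regioisomers, interconverting) | COC(OC)C1(C)CC(=C1)N1C(c2ccccc2)CCC1c1ccccc1 | intermediate (not isolated)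
10 | trans-1-[7-(dimethoxymethyl)-4,7-dimethyl-2-oxobicyclo[3.1.1]heptan-6-ylidene]-2,5-diphenylpyrrolidin-1-ium chloride (cage as in 11) | [Cl-].[N+]3(=C1[C@H]2C(=O)CC(C)[C@@H]1[C@@]2(C)C(OC)OC)C(c4ccccc4)CCC3c3ccccc3 | intermediate (not isolated)
11 | (1R,5R,7R)-7-(dimethoxymethyl)-4,7-dimethylbicyclo[3.1.1]heptane-2,6-dione (C4 epimers; 7-methyl syn to the C2–C4 bridge) | O=C1[C@H]2C(=O)CC(C)[C@@H]1[C@@]2(C)C(OC)OC | intermediate
12 | (1R,5R,6R)-4,6-dimethyl-2,7-dioxobicyclo[3.1.1]heptane-6-carbaldehyde (C4 epimers) | O=C1[C@H]2C(=O)CC(C)[C@@H]1[C@@]2(C)C=O | intermediate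
13 | (1R,5R,6R)-4,6-dimethyl-7-oxo-2-[(triisopropylsilyl)oxy]bicyclo[3.1.1]hept-2-ene-6-carbaldehyde (C4 epimers) | O=C1[C@H]2C(O[Si](C(C)C)(C(C)C)C(C)C)=CC(C)[C@@H]1[C@@]2(C)C=O | intermediate
14 | 3-methylbut-3-en-2-one | CC(=O)C(C)=C | starting material
15 | (3-methylbuta-1,3-dien-2-yl) diisopinocampheylborinate (isopinocampheyl groups from (+)-α-pinene) | C=C(C)C(=C)OB([C@@H]1C[C@@H]2C[C@H]([C@H]1C)C2(C)C)[C@@H]1C[C@@H]2C[C@H]([C@H]1C)C2(C)C | intermediate (not isolated)
16 | (1R,5R,6R)-6-[(1R)-1-hydroxy-4-methyl-3-oxopent-4-en-1-yl]-4,6-dimethyl-2-[(triisopropylsilyl)oxy]bicyclo[3.1.1]hept-2-en-7-one (C4 epimers) | O=C1[C@H]2C(O[Si](C(C)C)(C(C)C)C(C)C)=CC(C)[C@@H]1[C@@]2(C)[C@H](O)CC(=O)C(C)=C | intermediate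
17 | 3-methylbut-2-enoyl chloride | CC(C)=CC(Cl)=O | starting material
18 | (1R)-1-[(1R,5R,6R)-4,6-dimethyl-7-oxo-2-[(triisopropylsilyl)oxy]bicyclo[3.1.1]hept-2-en-6-yl]-4-methyl-3-oxopent-4-en-1-yl 3-methylbut-2-enoate (C4 epimers) | O=C1[C@H]2C(O[Si](C(C)C)(C(C)C)C(C)C)=CC(C)[C@@H]1[C@@]2(C)[C@H](OC(=O)C=C(C)C)CC(=O)C(C)=C | intermediate
19 | copper enolate of 18 at C5=C6 (monovalent copper, triphenylphosphine ligands omitted) | O=C1[C@H]2C(O[Si](C(C)C)(C(C)C)C(C)C)=CC(C)[C@@H]1[C@@]2(C)[C@H](OC(=O)C=C(C)C)CC(O[Cu])=C(C)C | intermediate (not isolated)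
20 | (1S,2R,3R,7R,8R)-7-hydroxy-2,6,6,9-tetramethyl-5-oxo-11-[(triisopropylsilyl)oxy]tricyclo[5.4.0.0^2,8]undec-10-en-3-yl 3-methylbut-2-enoate (C9 epimers; 7-OH syn to the C9–C11 bridge) | CC(C)=CC(=O)O[C@@H]1CC(=O)C(C)(C)[C@]2(O)[C@H]3C(O[Si](C(C)C)(C(C)C)C(C)C)=CC(C)[C@@H]2[C@]31C | intermediate
21 | (1S,2R,3R,5R,7R,8R)-5,7-dihydroxy-2,6,6,9-tetramethyl-11-[(triisopropylsilyl)oxy]tricyclo[5.4.0.0^2,8]undec-10-en-3-yl 3-methylbut-2-enoate (C9 epimers) | CC(C)=CC(=O)O[C@@H]1C[C@@H](O)C(C)(C)[C@]2(O)[C@H]3C(O[Si](C(C)C)(C(C)C)C(C)C)=CC(C)[C@@H]2[C@]31C | intermediate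
22 | 3-methylbutanoyl chloride | CC(C)CC(Cl)=O | starting material
23 | (1S,2R,3R,5R,7R,8R)-7-hydroxy-2,6,6,9-tetramethyl-5-[(3-methylbutanoyl)oxy]-11-[(triisopropylsilyl)oxy]tricyclo[5.4.0.0^2,8]undec-10-en-3-yl 3-methylbut-2-enoate (C9 epimers) | CC(C)=CC(=O)O[C@@H]1C[C@@H](OC(=O)CC(C)C)C(C)(C)[C@]2(O)[C@H]3C(O[Si](C(C)C)(C(C)C)C(C)C)=CC(C)[C@@H]2[C@]31C | intermediate
24 | methyl (1S,2R,3R,5R,7R,8R)-2,6,6,9-tetramethyl-5-[(3-methylbutanoyl)oxy]-3-[(3-methylbut-2-enoyl)oxy]-11-[(triisopropylsilyl)oxy]tricyclo[5.4.0.0^2,8]undec-10-en-7-yl oxalate (C9 epimers) | CC(C)=CC(=O)O[C@@H]1C[C@@H](OC(=O)CC(C)C)C(C)(C)[C@]2(OC(=O)C(=O)OC)[C@H]3C(O[Si](C(C)C)(C(C)C)C(C)C)=CC(C)[C@@H]2[C@]31C | intermediate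
25 | (1R,2R,3R,5R,7S,8S)-2,6,6,9-tetramethyl-5-[(3-methylbutanoyl)oxy]-11-[(triisopropylsilyl)oxy]tricyclo[5.4.0.0^2,8]undec-10-en-3-yl 3-methylbut-2-enoate (C9 epimers) | CC(C)=CC(=O)O[C@@H]1C[C@@H](OC(=O)CC(C)C)C(C)(C)[C@@H]2[C@H]3C(O[Si](C(C)C)(C(C)C)C(C)C)=CC(C)[C@@H]2[C@]31C | intermediate
26 | (1R,2R,3R,5R,7S,8R)-2,6,6,9-tetramethyl-5-[(3-methylbutanoyl)oxy]-11-oxotricyclo[5.4.0.0^2,8]undec-9-en-3-yl 3-methylbut-2-enoate (CNP0335239.1) | CC(C)=CC(=O)O[C@@H]1C[C@@H](OC(=O)CC(C)C)C(C)(C)[C@@H]2[C@H]3C(=O)C=C(C)[C@@H]2[C@]31C | target

## Step count and risks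

Total: 14 steps. Longest linear sequence: 14 steps (1 to 26); all other inputs (3, 7, 8, 14, 17, 22) are purchased.

**Step 4 (key step).** Three things may go wrong. Enamine formation on the strained ring may stall. The sequence may stop after the first bond, because the second closure must build a bridged non-enolisable dione. The amine may discriminate poorly between the enantiotopic α-carbons, or a change of mechanism (C-acylation first) may affect which hand of the amine is needed. Fallback with known chemistry, from 6 to 11: condensation of 6 with SAMP gives the hydrazone (S)-N-[3-(dimethoxymethyl)-3-methylcyclobutylidene]-2-(methoxymethyl)pyrrolidin-1-amine F1. Deprotonation with LDA and conjugate addition to methyl (E)-but-2-enoate forms C8–C9 under auxiliary control and gives the adduct hydrazone F2. Ozonolytic cleavage at −78 °C releases the keto ester methyl 3-[(1R,2S)-2-(dimethoxymethyl)-2-methyl-4-oxocyclobutyl]butanoate F3, and LiOH gives the keto acid F4. LDA/TMSCl converts F4 into the silyl ester silyl enol ether F5 (enolised toward the free methylene C1). Oxalyl chloride turns the silyl ester into the acid chloride, which C-acylates the enol ether under ZnCl2 to close C1–C11 and return 11. RAMP is used instead if the sense requires it.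

**Step 6.** The new enol ether may add to the silyl-activated aldehyde (Mukaiyama-type self-condensation), or silylation may stall, because aldehyde and enol ether coexist under a silyl triflate. Fallback, from 11 to 13, reverses the order: LiHMDS/TIPSOTf at −78 °C on the acetal gives (1R,5R,7R)-7-(dimethoxymethyl)-4,7-dimethyl-2-[(triisopropylsilyl)oxy]bicyclo[3.1.1]hept-2-en-6-one F6, in which no aldehyde is present. The acetal is then opened under non-protic conditions (TESOTf, 2,4,6-collidine, then water) to give 13.

**Step 7.** Facial control by the boron ligands may be modest for a methyl ketone enolate and a neopentyl aldehyde, which would erode the C3 ratio; the chloroborane may also exchange with the enol ether. Fallback, from 13 to 16, uses an auxiliary: the divalent tin enolate (Sn(OTf)2, N-ethylpiperidine) of 3-acetyl-(4S)-4-isopropyl-1,3-thiazolidine-2-thione adds to 13 to give the aldol imide F7. Ethanethiol and imidazole convert it into the S-ethyl thioester F8. Fukuyama coupling with isopropenylzinc bromide and PdCl2(PPh3)2 installs the isopropenyl ketone and returns 16; the organozinc should not touch the C7 ketone.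

**Step 9.** The copper enolate may be protonated on work-up without closing the hindered C6–C7 bond, or hydride may reduce the C7 ketone. Fallback, from 18 to 20: RhCl(PPh3)3-catalysed 1,4-hydrosilylation with Et3SiH gives the tetrasubstituted triethylsilyl enol ether F9. BF3·OEt2 at −78 °C then activates the C7 ketone for an intramolecular Mukaiyama aldol, and aqueous work-up returns 20.

**Step 12.** Acylation of the tertiary C7 hydroxyl may stall, because it is flanked by quaternary C6 and lies under the C9–C11 bridge. Fallback, from 23 to 25: deprotonation with KHMDS at −78 °C, capture with CS2 and then MeI gives the S-methyl xanthate F10, using the small electrophile on the alkoxide. Barton–McCombie reduction (Bu3SnH, AIBN) then gives 25 directly; Chugaev elimination is impossible because C6 is quaternary and C1 and C8 are bridgeheads.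

## Further compounds

F1 | step 4 | (S)-N-[3-(dimethoxymethyl)-3-methylcyclobutylidene]-2-(methoxymethyl)pyrrolidin-1-amine | COC[C@@H]1CCCN1N=C1CC(C)(C(OC)OC)C1
F2 | step 4 | methyl 3-[(1R,2S)-2-(dimethoxymethyl)-4-{[(2S)-2-(methoxymethyl)pyrrolidin-1-yl]imino}-2-methylcyclobutyl]butanoate (C3 epimers) | COC[C@@H]1CCCN1N=C1C[C@](C)(C(OC)OC)[C@H]1C(C)CC(=O)OC
F3 | step 4 | methyl 3-[(1R,2S)-2-(dimethoxymethyl)-2-methyl-4-oxocyclobutyl]butanoate (C3 epimers) | O=C1C[C@](C)(C(OC)OC)[C@H]1C(C)CC(=O)OC
F4 | step 4 | 3-[(1R,2S)-2-(dimethoxymethyl)-2-methyl-4-oxocyclobutyl]butanoic acid (C3 epimers) | O=C1C[C@](C)(C(OC)OC)[C@H]1C(C)CC(=O)O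
F5 | step 4 | trimethylsilyl 3-[(1R,4S)-4-(dimethoxymethyl)-4-methyl-2-[(trimethylsilyl)oxy]cyclobut-2-en-1-yl]butanoate (C3 epimers) | C[Si](C)(C)OC1=C[C@](C)(C(OC)OC)[C@H]1C(C)CC(=O)O[Si](C)(C)C
F6 | step 6 | (1R,5R,7R)-7-(dimethoxymethyl)-4,7-dimethyl-2-[(triisopropylsilyl)oxy]bicyclo[3.1.1]hept-2-en-6-one (C4 epimers) | O=C1[C@H]2C(O[Si](C(C)C)(C(C)C)C(C)C)=CC(C)[C@@H]1[C@@]2(C)C(OC)OC
F7 | step 7 | (4S)-3-[(3R)-3-hydroxy-3-{(1R,5R,6R)-4,6-dimethyl-7-oxo-2-[(triisopropylsilyl)oxy]bicyclo[3.1.1]hept-2-en-6-yl}propanoyl]-4-(propan-2-yl)-1,3-thiazolidine-2-thione | O=C1[C@H]2C(O[Si](C(C)C)(C(C)C)C(C)C)=CC(C)[C@@H]1[C@@]2(C)[C@H](O)CC(=O)N1C(=S)SC[C@@H]1C(C)C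
F8 | step 7 | S-ethyl (3R)-3-hydroxy-3-{(1R,5R,6R)-4,6-dimethyl-7-oxo-2-[(triisopropylsilyl)oxy]bicyclo[3.1.1]hept-2-en-6-yl}propanethioate | O=C1[C@H]2C(O[Si](C(C)C)(C(C)C)C(C)C)=CC(C)[C@@H]1[C@@]2(C)[C@H](O)CC(=O)SCC
F9 | step 9 | (1R)-1-[(1R,5R,6R)-4,6-dimethyl-7-oxo-2-[(triisopropylsilyl)oxy]bicyclo[3.1.1]hept-2-en-6-yl]-4-methyl-3-[(triethylsilyl)oxy]pent-3-en-1-yl 3-methylbut-2-enoate | O=C1[C@H]2C(O[Si](C(C)C)(C(C)C)C(C)C)=CC(C)[C@@H]1[C@@]2(C)[C@H](OC(=O)C=C(C)C)CC(O[Si](CC)(CC)CC)=C(C)C
F10 | step 12 | O-[C7 of 23] S-methyl carbonodithioate (xanthate of 23, other groups unchanged) | CC(C)=CC(=O)O[C@@H]1C[C@@H](OC(=O)CC(C)C)C(C)(C)[C@]2(OC(=S)SC)[C@H]3C(O[Si](C(C)C)(C(C)C)C(C)C)=CC(C)[C@@H]2[C@]31C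
A1 | alternative 1 | (2E,6E)-farnesyl diphosphate | CC(C)=CCC/C(C)=C/CC/C(C)=C/COP(=O)(O)OP(=O)(O)O
A2 | alternative 1 | α-longipinene (enantiomer matching the target) | C1CCC(C)(C)[C@@H]2[C@H]3CC=C(C)[C@@H]2[C@]31C
A3 | alternative 2 | cis-fused 5-(tert-butyldimethylsilyloxy)-7-(4-methoxybenzyloxy)-2,6,6,9-tetramethyl-11-(triisopropylsilyloxy)bicyclo[5.4.0]undec-9-en-3-one | O=C1C[C@@H](O[Si](C)(C)C(C)(C)C)C(C)(C)[C@@H](OCc2ccc(OC)cc2)[C@@H]3C(C)=CC(O[Si](C(C)C)(C(C)C)C(C)C)C[C@@]31C
A4 | alternative 3 | (1R,2R,3R,5R,7S,8R)-3-hydroxy-2,6,6,9-tetramethyl-11-oxotricyclo[5.4.0.0^2,8]undec-9-en-5-yl 3-methylbutanoate | O[C@@H]1C[C@@H](OC(=O)CC(C)C)C(C)(C)[C@@H]2[C@H]3C(=O)C=C(C)[C@@H]2[C@]31C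
A5 | alternative 3 | 3-methylbutanal | CC(C)CC=O
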